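**Retrosynthetic overview**
- The strategy rests on the unbranched nonadecyl chain on C2 of the cyclohexa-2,5-diene-1,4-dione ring. It is cut at the handle-free CH2–CH2 bond between chain carbons 2 and 3, counted from the ring.
- Both halves are carboxylic acids that lose CO2 at a platinum anode: a 3-(2,5-dimethoxyphenyl)propanoic acid supplies the ring with its two-carbon arm, and stearic acid supplies the C17 tail (crossed Kolbe coupling).
- The acid arm traces back to 2,5-dimethoxybenzaldehyde and malonic acid (Knoevenagel–Doebner condensation, then hydrogenation).
- No ring is formed: the single six-membered carbocycle is bought as the arene and is oxidised last, anodically to the quinone bisketal and then by hydrolysis to the quinone.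

Key step: step 3

Remark on the chemistry: in the final hydrolysis the ketal that ionises first is assumed to be the one not adjacent to the chain-bearing ring carbon, because its cation is stabilised by the alkyl group. The other monoketal would converge on the same quinone.

**Step 1**
Reactants: 1 2,5-dimethoxybenzaldehyde; 2 malonic acid
Product: 4 (E)-3-(2,5-dimethoxyphenyl)acrylic acid, via arylidenemalonic acid 3 (not isolated)
Conditions: 2 (2 equiv), piperidine (cat.), pyridine, 90 °C then reflux until gas evolution stops; aq. HCl work-up, recrystallisation
Reagents that add atoms: none
Why: Knoevenagel–Doebner condensation, in which the amine-activated aldehyde condenses with malonic acid to the arylidenemalonic acid, and decarboxylation in hot pyridine should deliver the thermodynamically preferred E acrylic acid without forming any stereocentre.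

**Step 2**
Reactants: 4 (E)-3-(2,5-dimethoxyphenyl)acrylic acid
Product: 5 3-(2,5-dimethoxyphenyl)propanoic acid
Conditions: H2 (1 atm), 10% Pd/C, EtOAc, rt
Reagents that add atoms: none
Why: Heterogeneous catalytic hydrogenation of a conjugated disubstituted alkene should saturate the side chain while leaving the arene, the aryl methyl ethers and the carboxylic acid untouched, and it removes the only stereogenic element of the intermediate.

**Step 3**
Reactants: 5 3-(2,5-dimethoxyphenyl)propanoic acid; 6 stearic acid (octadecanoic acid)
Product: 7 1,4-dimethoxy-2-nonadecylbenzene
Conditions: 6 in about five-fold excess, NaOMe (about 0.05 equiv per CO2H), MeOH–hexane, 50 °C, Pt anode and Pt cathode, undivided cell, constant current at high anodic current density (about 0.25 A per cm2), occasional polarity reversal, until the electrolyte turns weakly alkaline; neutral fraction chromatographed on silica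
Reagents that add atoms: none
Why: At smooth platinum and high current density in weakly acidic methanol both carboxylates are discharged to acyloxy radicals, which lose CO2, and the 2-(2,5-dimethoxyphenyl)ethyl and heptadecyl radicals, generated side by side in the adsorbed carboxylate layer, combine to the new CH2–CH2 bond between chain carbons 2 and 3 (crossed Kolbe electrolysis). The closest known reaction type is the mixed Kolbe coupling of a 3-arylpropanoic acid with a straight-chain fatty acid, both partners being unbranched primary acids, the class that gives radical coupling and not carbocation products. No ring is closed and no stereocentre is formed; the primary arylethyl radical has no favourable cyclisation onto its own ring, its 1,2-aryl shift is degenerate, and it has no productive β-scission. The step needs chemoselectivity for the cross product over the homodimer of 5, which the several-fold excess of inexpensive 6 should secure, the surplus ending as a non-polar C34 alkane that is washed off silica with hexane ahead of 7. It also needs decarboxylation to outrun oxidation of the electron-rich ring, which the dense carboxylate film of the Kolbe regime favours by keeping neutral arene and solvent away from the anode. Ring methoxylation that still occurs leads toward the oxidation level that step 4 installs on purpose, so a neutral fraction containing such material can be carried into step 4.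

**Step 4**
Reactants: 7 1,4-dimethoxy-2-nonadecylbenzene
Product: 8 3,3,6,6-tetramethoxy-1-nonadecylcyclohexa-1,4-diene
Conditions: KOH (1% w/v), MeOH–THF, Pt anode and Pt cathode, undivided cell, constant current, 0 °C to rt, charge passed until 7 is consumed; basic work-up, used crude
Reagents that add atoms: methanol, CO
Why: Anodic bis-methoxylation of a 1,4-dimethoxyarene (oxidation to the arene radical cation, methoxide capture at one methoxy-bearing carbon, a second electron transfer and capture at the para methoxy-bearing carbon) should give the quinone bisketal, the alkaline methanol keeping the acid-labile ketals intact and the saturated chain staying inert.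

**Step 5**
Reactants: 8 3,3,6,6-tetramethoxy-1-nonadecylcyclohexa-1,4-diene
Product: 10 2-nonadecylcyclohexa-2,5-diene-1,4-dione (2-nonadecyl-1,4-benzoquinone), via dienone monoketal 9 (not isolated)
Conditions: 1 M aq. H2SO4, THF, rt (gentle warming if the second ketal is slow), dark; extraction, recrystallisation
Reagents that add atoms: water, O
Why: Acid-catalysed hydrolysis of the two allylic dimethyl ketals (quinone bisketal hydrolysis) proceeds by ionisation to a dienyl oxocarbenium ion, capture by water and loss of methanol, giving first the dienone monoketal and then the quinone, and a non-nucleophilic acid is chosen so that nothing adds to the quinone.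

**Compound list**
1 | 2,5-dimethoxybenzaldehyde | COc1ccc(OC)c(C=O)c1 | starting material
2 | malonic acid | OC(=O)CC(=O)O | starting material
3 | 2-[(2,5-dimethoxyphenyl)methylidene]propanedioic acid (arylidenemalonic acid, not isolated) | COc1ccc(OC)c(C=C(C(=O)O)C(=O)O)c1 | intermediate
4 | (E)-3-(2,5-dimethoxyphenyl)acrylic acid | COc1ccc(OC)c(/C=C/C(=O)O)c1 | intermediate
5 | 3-(2,5-dimethoxyphenyl)propanoic acid | COc1ccc(OC)c(CCC(=O)O)c1 | intermediate
6 | stearic acid (octadecanoic acid) | CCCCCCCCCCCCCCCCCC(=O)O | starting material
7 | 1,4-dimethoxy-2-nonadecylbenzene | CCCCCCCCCCCCCCCCCCCc1cc(OC)ccc1OC | intermediate
8 | 3,3,6,6-tetramethoxy-1-nonadecylcyclohexa-1,4-diene | CCCCCCCCCCCCCCCCCCCC1=CC(OC)(OC)C=CC1(OC)OC | intermediate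
9 | 4,4-dimethoxy-3-nonadecylcyclohexa-2,5-dien-1-one (dienone monoketal, not isolated) | CCCCCCCCCCCCCCCCCCCC1=CC(=O)C=CC1(OC)OC | intermediate
10 | 2-nonadecylcyclohexa-2,5-diene-1,4-dione (2-nonadecyl-1,4-benzoquinone) | CCCCCCCCCCCCCCCCCCCC1=CC(=O)C=CC1=O | target

**Total step count:** 5
**Longest linear sequence:** 5 steps (1 to 4 to 5 to 7 to 8 to 10); stearic acid 6 enters as a bought partner in step 3.

**Steps most likely to fail**

Step 3 (crossed Kolbe coupling). The electron-rich ring may be oxidised at the anode before the carboxylate is discharged, and the waxy hydrocarbon by-product may film over the anode; both lower the share of cross-coupling. The fallback replaces the anodic radical union by an olefination; it sets out from compound 1 and returns to the route at compound 7. Commercial octadecyltriphenylphosphonium bromide is deprotonated with KOtBu in THF at 0 °C to octadecylidene(triphenyl)phosphorane F1. This ylide is condensed with 1 in a Wittig reaction to give 1,4-dimethoxy-2-(nonadec-1-en-1-yl)benzene F2, expected as a mainly Z mixture of alkene isomers. Hydrogenation (H2, 10% Pd/C, EtOAc, rt) removes the alkene and its geometry and should give 7.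

Step 4 (anodic bis-methoxylation). Conversion may stall because the long-chain arene dissolves poorly in alkaline methanol and coats the electrode, and methoxylation at the benzylic CH2 may compete with ring addition. The fallback replaces the electrolysis by a chemical one-electron oxidant; it sets out from compound 7 and returns at compound 10, leaving out 8. Oxidative demethylation with (NH4)2Ce(NO3)6 in MeCN–H2O with CH2Cl2 as cosolvent at 0 °C, the arene being added to the oxidant so that the oxidant stays in excess, should give the quinone directly. No new compound is made on the way.

Step 5 (bisketal hydrolysis). The reaction may stop at the monoketal stage because the lipophilic substrate partitions away from the aqueous acid, and prolonged acid exposure may degrade the quinone. The fallback forms the quinone under neutral conditions; it sets out from compound 7 and returns at compound 10, leaving out 8. Both methyl ethers are cleaved with 48% aq. HBr in AcOH at reflux to give 2-nonadecylbenzene-1,4-diol F3. The hydroquinone is then dehydrogenated with Ag2O (Et2O, MgSO4, rt) to 10.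

**Further compounds**
F1 | step 3 | octadecylidene(triphenyl)phosphorane | CCCCCCCCCCCCCCCCCC=P(c1ccccc1)(c1ccccc1)c1ccccc1
F2 | step 3 | (Z)-1,4-dimethoxy-2-(nonadec-1-en-1-yl)benzene (major isomer of a Z/E mixture) | CCCCCCCCCCCCCCCCC/C=C\c1cc(OC)ccc1OC
F0 | step 4 | none | none
F3 | step 5 | 2-nonadecylbenzene-1,4-diol | CCCCCCCCCCCCCCCCCCCc1cc(O)ccc1O
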